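**Strategy**

The route rests on disconnecting the benzylic C7–O bond of the oxolane ring that carries the syringyl ring B (C7 = benzylic carbon on ring B; C9′ = OCH2 carbon of the guaiacyl half). The key step copies lignan biosynthesis: an open-chain 1,4-diaryl-2,3-bis(hydroxymethyl)butane with C8 and C8′ already set is ionised by mild acid to the ring-B p-quinone methide at C7, exploiting the phenolic oxygen para to C7; the C9′ hydroxyl closes the O–C7 ring by 5-exo oxa-1,6-addition, the C9 hydroxyl closes the second ring at C7′, and both aryl-bearing centres are set exo. The erythro arylglycerol ether is then built on the freed ring-B phenol by an auxiliary-controlled anti glycolate aldol.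

Key step: step 6

Labels: ring A = guaiacyl ring on C7′, ring B = syringyl ring on C7, ring C = guaiacyl ring on C7″; C7/C8/C9 = benzylic CH, bridgehead CH and OCH2 of the ring-B half, primed atoms the same for the ring-A half, C7″–C9″ = glycerol chain.

Assumption: the MgCl2-catalysed anti-aldol of N-acyloxazolidinones is taken to run through the chelated Z-enolate with the aldehyde approaching the face opposite the benzyl group; the (R)-auxiliary in 14 is chosen on that basis, and 14 is taken as a commercial reagent.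

**Route**

Step 1
Reactants: 1 syringaldehyde (4-hydroxy-3,5-dimethoxybenzaldehyde)
Product: 2 4-formyl-2,6-dimethoxyphenyl pivalate
Conditions: PivCl, Et3N, DMAP (cat.), CH2Cl2, 0 °C to rt
Reagents that add atoms: pivaloyl chloride, CC(C)(C)C(Cl)=O
Why: DMAP-catalysed O-acylation masks the phenol, makes the aldehyde a better aldol acceptor and installs a group that the later LiAlH4 step removes without an extra operation.

Step 2
Reactants: 2 4-formyl-2,6-dimethoxyphenyl pivalate; 3 methyl 4-oxobutanoate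
Product: 6 (R)-4-[(R)-hydroxy(3,5-dimethoxy-4-pivaloyloxyphenyl)methyl]oxolan-2-one, via aldol aldehyde 4 (not isolated), via diol ester 5 (not isolated)
Conditions: L-proline (30 mol %), DMF, 4 °C; then NaBH4, MeOH, −20 to 0 °C; aq. NH4Cl
Reagents that add atoms: none
Why: Proline-catalysed direct asymmetric cross-aldol reaction (enamine catalysis), in which the E-enamine of 3 adds to the aryl aldehyde through the carboxylic-acid-bound chair transition state to set C8 (the later 8R centre) and the anti C7 carbinol, after which hydride reduction of the aldehyde and lactonisation of the primary alcohol onto the methyl ester give the lactone.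

Step 3
Reactants: 6 (R)-4-[(R)-hydroxy(3,5-dimethoxy-4-pivaloyloxyphenyl)methyl]oxolan-2-one
Product: 7 (R)-4-[(R)-(tert-butyldimethylsilyloxy)(3,5-dimethoxy-4-pivaloyloxyphenyl)methyl]oxolan-2-one
Conditions: TBSOTf, 2,6-lutidine, CH2Cl2, −78 to 0 °C
Reagents that add atoms: tert-butyldimethylsilyl triflate, CC(C)(C)[Si](C)(C)OS(=O)(=O)C(F)(F)F
Why: Silylation of the benzylic alcohol prevents alkoxide-triggered translactonisation in the enolate step (which would reverse the facial sense of the next bond formation) and turns the C7 oxygen into the group that leaves in step 6.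

Step 4
Reactants: 7 (R)-4-[(R)-(tert-butyldimethylsilyloxy)(3,5-dimethoxy-4-pivaloyloxyphenyl)methyl]oxolan-2-one; 8 4-(allyloxy)-3-methoxybenzaldehyde
Product: 9 (3S,4R)-3-[hydroxy(4-allyloxy-3-methoxyphenyl)methyl]-4-[(R)-(tert-butyldimethylsilyloxy)(3,5-dimethoxy-4-pivaloyloxyphenyl)methyl]oxolan-2-one (both C7′ carbinol epimers)
Conditions: LiN(SiMe3)2, THF, −78 °C; then 8; AcOH quench at −78 °C
Reagents that add atoms: none
Why: Lithium enolate aldol addition in which the lactone enolate is attacked anti to the bulky C8 substituent, setting C8′ trans to C8 (the later 8′R centre), while the C7′ carbinol configuration is immaterial because step 6 re-sets it.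

Step 5
Reactants: 9 (3S,4R)-3-[hydroxy(4-allyloxy-3-methoxyphenyl)methyl]-4-[(R)-(tert-butyldimethylsilyloxy)(3,5-dimethoxy-4-pivaloyloxyphenyl)methyl]oxolan-2-one
Product: 10 (2R,3R)-2-[(R)-(tert-butyldimethylsilyloxy)(4-hydroxy-3,5-dimethoxyphenyl)methyl]-3-[hydroxy(4-allyloxy-3-methoxyphenyl)methyl]butane-1,4-diol
Conditions: LiAlH4, THF, 0 °C; aq. potassium sodium tartrate; used without delay
Reagents that add atoms: none
Why: Hydride reduction opens the lactone to the 1,4-diol and cleaves the aryl pivalate in the same operation, freeing the ring-B phenol needed for quinone methide formation without touching a stereocentre.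

Step 6
Reactants: 10 (2R,3R)-2-[(R)-(tert-butyldimethylsilyloxy)(4-hydroxy-3,5-dimethoxyphenyl)methyl]-3-[hydroxy(4-allyloxy-3-methoxyphenyl)methyl]butane-1,4-diol
Product: 13 4-[(1S,3aR,4S,6aR)-4-(4-allyloxy-3-methoxyphenyl)tetrahydro-1H,3H-furo[3,4-c]furan-1-yl]-2,6-dimethoxyphenol, via quinone methide 11 (not isolated), via monocyclic oxolane 12 (not isolated)
Conditions: TsOH·H2O (10 mol %), CH2Cl2/THF (10:1), 0 °C to rt; Et3N quench at full conversion
Reagents that add atoms: none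
Why: Acid-catalysed loss of the C7 silyloxy group from the p-hydroxybenzylic position gives the ring-B p-quinone methide 11 (as its O-protonated form), the intermediate of lignan biosynthesis, and the C9′ hydroxyl adds to C7 by oxa-1,6-addition to give 12; the closest known reaction type is the acid-mediated cyclodehydration of 1,4-diaryl-2,3-bis(hydroxymethyl)butane-1,4-diols to furofurans. This first ring (O–C7) closes in 5-exo-trig mode on the exocyclic methide carbon, and the second ring closes in the same mode when the C9 hydroxyl captures the p-alkoxybenzylic cation at C7′. C7 is set by C8: the methide reacts in the conformer with C8–H eclipsing the ring plane (least allylic strain) and the tethered oxygen attacks so that ring B ends trans to the C8 substituent on the exo face, and C7′ is set in the same way by C8′ whatever its configuration in 10. The step needs chemoselectivity for the primary C9′ hydroxyl over the C7′ hydroxyl (which would give a 2,5-diaryloxolane) and kinetic control against C7/C7′ epimerisation and Friedel–Crafts closure onto the facing arene. The first is secured because the competing bis-benzylic ether re-ionises under the conditions while the 4-exo alternative (C9 hydroxyl on C7) is not viable, and the second by catalytic acid, low temperature and an early quench.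

Step 7
Reactants: 13 4-[(1S,3aR,4S,6aR)-4-(4-allyloxy-3-methoxyphenyl)tetrahydro-1H,3H-furo[3,4-c]furan-1-yl]-2,6-dimethoxyphenol; 14 (R)-4-benzyl-3-(chloroacetyl)oxazolidin-2-one
Product: 15 (R)-4-benzyl-3-{2-[4-((1S,3aR,4S,6aR)-4-(4-allyloxy-3-methoxyphenyl)tetrahydro-1H,3H-furo[3,4-c]furan-1-yl)-2,6-dimethoxyphenoxy]acetyl}oxazolidin-2-one
Conditions: Cs2CO3, MeCN, rt to 40 °C
Reagents that add atoms: none
Why: Williamson ether synthesis in which the only free phenol (ring B) displaces the activated α-chloride of the imide, placing the glycolate unit on O4 of ring B.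

Step 8
Reactants: 15 (R)-4-benzyl-3-{2-[4-((1S,3aR,4S,6aR)-4-(4-allyloxy-3-methoxyphenyl)tetrahydro-1H,3H-furo[3,4-c]furan-1-yl)-2,6-dimethoxyphenoxy]acetyl}oxazolidin-2-one; 8 4-(allyloxy)-3-methoxybenzaldehyde
Product: 16 (R)-4-benzyl-3-[(2S,3S)-3-(4-allyloxy-3-methoxyphenyl)-2-{4-[(1S,3aR,4S,6aR)-4-(4-allyloxy-3-methoxyphenyl)tetrahydro-1H,3H-furo[3,4-c]furan-1-yl]-2,6-dimethoxyphenoxy}-3-(trimethylsilyloxy)propanoyl]oxazolidin-2-one
Conditions: MgCl2 (20 mol %), Et3N, Me3SiCl, EtOAc, rt; filtration through Et3N-deactivated silica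
Reagents that add atoms: chlorotrimethylsilane, C[Si](C)(C)Cl
Why: Magnesium-halide-catalysed direct anti-aldol reaction of an N-acyloxazolidinone, in which soft enolisation gives the chelated Z-enolate, the non-enolisable aldehyde adds opposite to the auxiliary benzyl group through a boat transition state to set C8″ and C7″ in the anti (erythro) sense, and silylation of the aldolate turns the catalyst over.

Step 9
Reactants: 16 (R)-4-benzyl-3-[(2S,3S)-3-(4-allyloxy-3-methoxyphenyl)-2-{4-[(1S,3aR,4S,6aR)-4-(4-allyloxy-3-methoxyphenyl)tetrahydro-1H,3H-furo[3,4-c]furan-1-yl]-2,6-dimethoxyphenoxy}-3-(trimethylsilyloxy)propanoyl]oxazolidin-2-one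
Product: 18 (1S,2R)-1-(4-allyloxy-3-methoxyphenyl)-2-{4-[(1S,3aR,4S,6aR)-4-(4-allyloxy-3-methoxyphenyl)tetrahydro-1H,3H-furo[3,4-c]furan-1-yl]-2,6-dimethoxyphenoxy}propane-1,3-diol, via silyl ether alcohol 17 (not isolated)
Conditions: NaBH4, THF/H2O (4:1), 0 °C to rt; then aq. citric acid, THF, rt
Reagents that add atoms: none
Why: Reductive cleavage of the N-acyloxazolidinone at the exocyclic carbonyl releases the primary alcohol and the auxiliary without touching C8″, and mild aqueous acid then hydrolyses the trimethylsilyl ether.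

Step 10
Reactants: 18 (1S,2R)-1-(4-allyloxy-3-methoxyphenyl)-2-{4-[(1S,3aR,4S,6aR)-4-(4-allyloxy-3-methoxyphenyl)tetrahydro-1H,3H-furo[3,4-c]furan-1-yl]-2,6-dimethoxyphenoxy}propane-1,3-diol
Product: 19 hedyotol C
Conditions: Pd(PPh3)4 (5 mol %), morpholine, THF, rt
Reagents that add atoms: none
Why: Tsuji–Trost-type deallylation (zerovalent palladium forms the π-allyl complex, morpholine captures it) frees both guaiacyl phenols under neutral conditions that leave the benzylic furofuran ethers and the benzylic alcohol untouched.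

**Compound list**

1 | syringaldehyde (4-hydroxy-3,5-dimethoxybenzaldehyde) | O=Cc1cc(OC)c(O)c(OC)c1 | starting material
2 | 4-formyl-2,6-dimethoxyphenyl pivalate | CC(C)(C)C(=O)Oc1c(OC)cc(C=O)cc1OC | intermediate
3 | methyl 4-oxobutanoate | COC(=O)CCC=O | starting material
4 | methyl (3S,4R)-3-formyl-4-hydroxy-4-(3,5-dimethoxy-4-pivaloyloxyphenyl)butanoate (not isolated) | COC(=O)C[C@H](C=O)[C@@H](O)c1cc(OC)c(OC(=O)C(C)(C)C)c(OC)c1 | intermediate
5 | methyl (3R,4R)-4-hydroxy-3-(hydroxymethyl)-4-(3,5-dimethoxy-4-pivaloyloxyphenyl)butanoate (not isolated) | COC(=O)C[C@H](CO)[C@@H](O)c1cc(OC)c(OC(=O)C(C)(C)C)c(OC)c1 | intermediate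
6 | (R)-4-[(R)-hydroxy(3,5-dimethoxy-4-pivaloyloxyphenyl)methyl]oxolan-2-one | O=C1C[C@H](CO1)[C@@H](O)c1cc(OC)c(OC(=O)C(C)(C)C)c(OC)c1 | intermediate
7 | (R)-4-[(R)-(tert-butyldimethylsilyloxy)(3,5-dimethoxy-4-pivaloyloxyphenyl)methyl]oxolan-2-one | O=C1C[C@H](CO1)[C@@H](O[Si](C)(C)C(C)(C)C)c1cc(OC)c(OC(=O)C(C)(C)C)c(OC)c1 | intermediate
8 | 4-(allyloxy)-3-methoxybenzaldehyde | C=CCOc1ccc(C=O)cc1OC | starting material
9 | (3S,4R)-3-[hydroxy(4-allyloxy-3-methoxyphenyl)methyl]-4-[(R)-(tert-butyldimethylsilyloxy)(3,5-dimethoxy-4-pivaloyloxyphenyl)methyl]oxolan-2-one, both C7′ epimers | C=CCOc1ccc(cc1OC)C(O)[C@H]1C(=O)OC[C@@H]1[C@@H](O[Si](C)(C)C(C)(C)C)c1cc(OC)c(OC(=O)C(C)(C)C)c(OC)c1 | intermediate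
10 | (2R,3R)-2-[(R)-(tert-butyldimethylsilyloxy)(4-hydroxy-3,5-dimethoxyphenyl)methyl]-3-[hydroxy(4-allyloxy-3-methoxyphenyl)methyl]butane-1,4-diol, both C7′ epimers | C=CCOc1ccc(cc1OC)C(O)[C@@H](CO)[C@H](CO)[C@@H](O[Si](C)(C)C(C)(C)C)c1cc(OC)c(O)c(OC)c1 | intermediate
11 | 4-[(2R,3R)-4-hydroxy-2,3-bis(hydroxymethyl)-4-(4-allyloxy-3-methoxyphenyl)butylidene]-2,6-dimethoxycyclohexa-2,5-dien-1-one, ring-B p-quinone methide (not isolated) | C=CCOc1ccc(cc1OC)C(O)[C@@H](CO)[C@H](CO)C=C1C=C(OC)C(=O)C(OC)=C1 | intermediate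
12 | 4-[(2S,3R,4R)-4-[hydroxy(4-allyloxy-3-methoxyphenyl)methyl]-3-(hydroxymethyl)oxolan-2-yl]-2,6-dimethoxyphenol (not isolated) | C=CCOc1ccc(cc1OC)C(O)[C@H]1CO[C@H](c2cc(OC)c(O)c(OC)c2)[C@H]1CO | intermediate
13 | 4-[(1S,3aR,4S,6aR)-4-(4-allyloxy-3-methoxyphenyl)tetrahydro-1H,3H-furo[3,4-c]furan-1-yl]-2,6-dimethoxyphenol (ring-A O-allyl ether of (+)-medioresinol) | C=CCOc1ccc(cc1OC)[C@H]1OC[C@H]2[C@@H]1CO[C@@H]2c1cc(OC)c(O)c(OC)c1 | intermediate
14 | (R)-4-benzyl-3-(chloroacetyl)oxazolidin-2-one | O=C(CCl)N1[C@H](Cc2ccccc2)COC1=O | starting material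
15 | (R)-4-benzyl-3-{2-[4-((1S,3aR,4S,6aR)-4-(4-allyloxy-3-methoxyphenyl)tetrahydro-1H,3H-furo[3,4-c]furan-1-yl)-2,6-dimethoxyphenoxy]acetyl}oxazolidin-2-one | C=CCOc1ccc(cc1OC)[C@H]1OC[C@H]2[C@@H]1CO[C@@H]2c1cc(OC)c(OCC(=O)N2[C@H](Cc3ccccc3)COC2=O)c(OC)c1 | intermediate
16 | (R)-4-benzyl-3-[(2S,3S)-3-(4-allyloxy-3-methoxyphenyl)-2-(aryloxy as in 15)-3-(trimethylsilyloxy)propanoyl]oxazolidin-2-one | C=CCOc1ccc(cc1OC)[C@H]1OC[C@H]2[C@@H]1CO[C@@H]2c1cc(OC)c(O[C@H](C(=O)N2[C@H](Cc3ccccc3)COC2=O)[C@@H](O[Si](C)(C)C)c2ccc(OCC=C)c(OC)c2)c(OC)c1 | intermediate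
17 | (2R,3S)-3-(4-allyloxy-3-methoxyphenyl)-2-(aryloxy as in 15)-3-(trimethylsilyloxy)propan-1-ol (not isolated) | C=CCOc1ccc(cc1OC)[C@H]1OC[C@H]2[C@@H]1CO[C@@H]2c1cc(OC)c(O[C@H](CO)[C@@H](O[Si](C)(C)C)c2ccc(OCC=C)c(OC)c2)c(OC)c1 | intermediate
18 | (1S,2R)-1-(4-allyloxy-3-methoxyphenyl)-2-{4-[(1S,3aR,4S,6aR)-4-(4-allyloxy-3-methoxyphenyl)tetrahydro-1H,3H-furo[3,4-c]furan-1-yl]-2,6-dimethoxyphenoxy}propane-1,3-diol | C=CCOc1ccc(cc1OC)[C@H]1OC[C@H]2[C@@H]1CO[C@@H]2c1cc(OC)c(O[C@H](CO)[C@@H](O)c2ccc(OCC=C)c(OC)c2)c(OC)c1 | intermediate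
19 | hedyotol C, (1S,2R)-1-(4-hydroxy-3-methoxyphenyl)-2-{4-[(1S,3aR,4S,6aR)-4-(4-hydroxy-3-methoxyphenyl)tetrahydro-1H,3H-furo[3,4-c]furan-1-yl]-2,6-dimethoxyphenoxy}propane-1,3-diol | COc1cc([C@H]2OC[C@H]3[C@@H]2CO[C@@H]3c2cc(OC)c(O[C@H](CO)[C@@H](O)c3ccc(O)c(OC)c3)c(OC)c2)ccc1O | target

**Step count and risks**

Total step count: 10. Longest linear sequence: 10 steps (1 to 19); the partners 3, 8 and 14 are purchased.

Steps most likely to fail:

1. Step 8. The aryloxy oxygen and its two flanking methoxy groups may compete for magnesium, which could erode the anti selectivity or reverse the enolate facial selectivity, and addition to the electron-rich aldehyde may be slow. The fallback sets out from 13 and returns at 18. Compound 13 is alkylated (Cs2CO3, MeCN) with (S)-4-benzyl-3-(chloroacetyl)oxazolidin-2-one to give the (S)-configured glycolate imide F1. An Evans syn-aldol reaction (Bu2BOTf, iPr2NEt, CH2Cl2, −78 °C, then 8) should give the (2S,3R) syn adduct F2, with C8″ correct and C7″ epimeric. A Mitsunobu reaction (4-nitrobenzoic acid, PPh3, DIAD, THF) inverts C7″ to give the (2S,3S) 4-nitrobenzoate F3. LiBH4 (THF/MeOH, 0 °C) then cleaves ester and auxiliary to give 18.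

2. Step 6. The product ethers may re-ionise under the acid, which would erode the C7/C7′ configuration, and the cations may be captured irreversibly by the facing electron-rich ring (Friedel–Crafts closure). The fallback sets out from 9 and returns at 15, closing the two rings in separate operations. Compound 9 is silylated (TBSOTf, 2,6-lutidine) to the bis-silyl lactone F4, and LiAlH4 gives the bis-silyl diol phenol F5. Warming with K2CO3 in MeCN generates the C7′-silylated quinone methide F6 by phenoxide-driven 1,6-elimination of silanolate. The C9′ hydroxyl then closes the O–C7 ring under base, where the product cannot re-ionise and the C7′ oxygen is blocked, to give the monocyclic oxolane silyl ether F7. Alkylation with 14 (Cs2CO3, MeCN) caps the phenol as the glycolate imide F8. Brief treatment with camphorsulfonic acid in CH2Cl2 at 0 °C closes only the second ring through the C7′ cation and gives 15.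

3. Step 2. Addition of the enamine to the aryl aldehyde may be slow, so that self-aldolisation of 3 consumes the donor and conversion stalls. The fallback sets out from 2 and returns at 6. (R)-4-Benzyloxazolidin-2-one is acylated with methyl 4-chloro-4-oxobutanoate (n-BuLi, THF, −78 °C) to the succinate imide F9. The MgCl2-catalysed anti-aldol reaction (Et3N, Me3SiCl, EtOAc) with 2 should give the silylated anti adduct F10. NaBH4 (THF/H2O) reduces the imide to the silylated hydroxy ester F11, which on mild acid work-up loses the silyl group and lactonises to 6.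

Further compounds
F1 | step 8 | (S)-4-benzyl-3-{2-[4-((1S,3aR,4S,6aR)-4-(4-allyloxy-3-methoxyphenyl)tetrahydro-1H,3H-furo[3,4-c]furan-1-yl)-2,6-dimethoxyphenoxy]acetyl}oxazolidin-2-one | C=CCOc1ccc(cc1OC)[C@H]1OC[C@H]2[C@@H]1CO[C@@H]2c1cc(OC)c(OCC(=O)N2[C@@H](Cc3ccccc3)COC2=O)c(OC)c1
F2 | step 8 | (S)-4-benzyl-3-[(2S,3R)-3-(4-allyloxy-3-methoxyphenyl)-3-hydroxy-2-(aryloxy as in F1)propanoyl]oxazolidin-2-one | C=CCOc1ccc(cc1OC)[C@H]1OC[C@H]2[C@@H]1CO[C@@H]2c1cc(OC)c(O[C@H](C(=O)N2[C@@H](Cc3ccccc3)COC2=O)[C@H](O)c2ccc(OCC=C)c(OC)c2)c(OC)c1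
F3 | step 8 | (S)-4-benzyl-3-[(2S,3S)-3-(4-allyloxy-3-methoxyphenyl)-3-(4-nitrobenzoyloxy)-2-(aryloxy as in F1)propanoyl]oxazolidin-2-one | C=CCOc1ccc(cc1OC)[C@H]1OC[C@H]2[C@@H]1CO[C@@H]2c1cc(OC)c(O[C@H](C(=O)N2[C@@H](Cc3ccccc3)COC2=O)[C@@H](OC(=O)c2ccc(cc2)[N+](=O)[O-])c2ccc(OCC=C)c(OC)c2)c(OC)c1
F4 | step 6 | C7′-O-tert-butyldimethylsilyl ether of 9 | C=CCOc1ccc(cc1OC)C(O[Si](C)(C)C(C)(C)C)[C@H]1C(=O)OC[C@@H]1[C@@H](O[Si](C)(C)C(C)(C)C)c1cc(OC)c(OC(=O)C(C)(C)C)c(OC)c1
F5 | step 6 | C7′-O-tert-butyldimethylsilyl ether of 10 | C=CCOc1ccc(cc1OC)C(O[Si](C)(C)C(C)(C)C)[C@@H](CO)[C@H](CO)[C@@H](O[Si](C)(C)C(C)(C)C)c1cc(OC)c(O)c(OC)c1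
F6 | step 6 | C7′-O-tert-butyldimethylsilyl ether of quinone methide 11 (not isolated) | C=CCOc1ccc(cc1OC)C(O[Si](C)(C)C(C)(C)C)[C@@H](CO)[C@H](CO)C=C1C=C(OC)C(=O)C(OC)=C1
F7 | step 6 | C7′-O-tert-butyldimethylsilyl ether of 12 | C=CCOc1ccc(cc1OC)C(O[Si](C)(C)C(C)(C)C)[C@H]1CO[C@H](c2cc(OC)c(O)c(OC)c2)[C@H]1CO
F8 | step 6 | ring-B O-[2-((R)-4-benzyl-2-oxooxazolidin-3-yl)-2-oxoethyl] ether of F7 | C=CCOc1ccc(cc1OC)C(O[Si](C)(C)C(C)(C)C)[C@H]1CO[C@H](c2cc(OC)c(OCC(=O)N3[C@H](Cc4ccccc4)COC3=O)c(OC)c2)[C@H]1CO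
F9 | step 2 | methyl 4-[(R)-4-benzyl-2-oxooxazolidin-3-yl]-4-oxobutanoate | COC(=O)CCC(=O)N1[C@H](Cc2ccccc2)COC1=O
F10 | step 2 | methyl (3S,4R)-3-[(R)-4-benzyl-2-oxooxazolidine-3-carbonyl]-4-(3,5-dimethoxy-4-pivaloyloxyphenyl)-4-(trimethylsilyloxy)butanoate | COC(=O)C[C@H](C(=O)N1[C@H](Cc2ccccc2)COC1=O)[C@@H](O[Si](C)(C)C)c1cc(OC)c(OC(=O)C(C)(C)C)c(OC)c1
F11 | step 2 | methyl (3R,4R)-3-(hydroxymethyl)-4-(3,5-dimethoxy-4-pivaloyloxyphenyl)-4-(trimethylsilyloxy)butanoate (not isolated) | COC(=O)C[C@H](CO)[C@@H](O[Si](C)(C)C)c1cc(OC)c(OC(=O)C(C)(C)C)c(OC)c1
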